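The constants, with partner as charged, sort this flask into two quick equilibria and a slower one-way leak, so count half-lives against that leak.

    intermediate ⇌ product + by-product (K1 = 0.0026 M, k1 = 0.92 /h)
    intermediate → decomposed reagent (k2 = 0.20 /h)
    substrate + partner ⇌ intermediate (K3 = 6.9 /M, k3 = 11 /M/h)

| flask | substrate | partner | time |
|---|---|---|---|
| amber | 0.012 M | 0.0750 M | 30 h |
| blue | 0.025 M | 0.0750 M | 30 h |
| violet | 0.050 M | 0.0750 M | 30 h |
| ochre | 0.10 M | 0.0750 M | 30 h |
| red | 0.20 M | 0.0750 M | 30 h |

- "hardly changes" means that all values lie within two and a half points (for a concentration: within two and a half percent of the largest)
- run time (amber): 30 h

1. [product] at the end for amber, blue, violet, ochre, red, in this order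
2. the shape of the row from first to last (rises, then falls / falls, then rises / rises all the way / hardly changes / falls all the way)

**First instants.** Take amber, where partner is charged at 6.25 times the substrate. With partner as charged, the binding of substrate to partner has a forward half-life of 0.84 h, and the split of intermediate into product and by-product has a forward half-life of 0.75 h. Both are shorter than the 3.5 h of the leak to decomposed reagent. So in amber I take the binding as balanced: with partner as charged, that puts intermediate at 0.52 of substrate, which is 34.1% of the two together.

**The rule.** Amber's run lasts 39.8 forward split half-lives, so I take product and by-product, made one for one, as keeping pace with the intermediate. Call 0.217 the split number, the split constant over the substrate charge. With each share a fraction of the substrate charge, the square of the product share then equals the split number times the intermediate share.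

**The middle.** Leaving product aside, I reckon that amber's pool of substrate and intermediate drains with a lifetime of 14.7 h, and 2.05 lifetimes pass.

**The end.** I reckon amber's intermediate share at 4.41%, so the rule gives a product share of 9.77%, or 0.00117 M.

**The row.** Ochre and red charge more substrate than partner, so partner is the limiting reagent, and each leaked intermediate takes one partner for good. The same reckoning on the partner charge, with substrate as charged, holds 40.8% of it bound in ochre and 58.0% in red, so I reckon that red's pool of partner and intermediate drains faster than ochre's. That gives 0.00262 M for ochre and 0.00187 M for red. My figures put ochre above amber and red, so I commit to a row that rises, then falls.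

The forecast gives 0.0013 M, 0.0019 M, 0.0027 M, 0.0031 M and 0.0026 M, a row that rises, then falls, holding that “at the high end it uses up the partner faster”.

**The result.** The flask gives 0.00132 M, 0.00189 M, 0.00260 M, 0.00307 M and 0.00262 M, so the row rises, then falls, turning at the 0.10 M substrate charge; amber, ochre and red stand above my figures. At the end red holds 4.05% of its partner charge. In amber, the split number 0.217 on the intermediate share 5.31% gives 10.7% of the substrate charge, and amber holds 11.0% as product. Ochre's split number is 0.0260; on its intermediate share 3.55% that gives 3.04%, and ochre holds 3.07% as product.

The numbers were set for the occasion; the result is computed.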